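**Plan**
- Retrosynthesis: the ester C(=O)–O bond is cut last in the forward sense; first, the saturated C10–C11 bond of the C25 acyl chain is traced back to a C10=C11 double bond, which is cut by olefin cross-metathesis.
- Forward: tyrosol (1) is acylated at its CH2OH with undec-10-enoic acid (2) to give ester 3 (C1–C10 plus one sacrificial CH2). Ester 3 is joined with hexadec-1-ene (4, C11–C25 plus one sacrificial CH2) to give pentacos-10-enoate 5, and hydrogenation gives target 6.
- Enabling feature: C3–C25 of the acyl chain is an unbranched run of methylenes with no substituent or stereocentre, so any of its C–C bonds can be a latent C=C. Placed at C10–C11, both halves become commodity terminal olefins.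
- The para-hydroxyphenyl ring needs no protection: a lipase acylates only the aliphatic OH, and Ru carbenes tolerate the free phenol.
- Stereochemistry: the target has no stereocentre; the E/Z geometry of 5 is erased by the hydrogenation.

Key step: step 2

Remark on the chemistry: alkene 5 is expected as an E/Z mixture and is drawn as its E isomer; this has no consequence for 6.

**Step 1**
Reactants: 1 tyrosol [2-(4-hydroxyphenyl)ethanol]; 2 undec-10-enoic acid
Product: 3 2-(4-hydroxyphenyl)ethyl undec-10-enoate
Conditions: Novozym 435 (immobilised Candida antarctica lipase B), 4 Å MS, t-BuOMe, 45 °C; 1 in slight excess (removed by aqueous wash)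
Reagents that add atoms: none
Why: Lipase-catalysed esterification: the serine acyl-enzyme formed from 2 should transfer the acyl group only to the unhindered primary aliphatic OH of 1, the phenolic OH being a poor nucleophile for this enzyme, while the sieves take up the water and pull the equilibrium towards 3.

**Step 2**
Reactants: 3 2-(4-hydroxyphenyl)ethyl undec-10-enoate; 4 hexadec-1-ene
Product: 5 2-(4-hydroxyphenyl)ethyl pentacos-10-enoate (E/Z mixture, drawn E)
Conditions: 4 (5 equiv), Hoveyda–Grubbs II (2.5 mol%), 1,4-benzoquinone (10 mol%), CH2Cl2 (0.1 M in 3), 40 °C, Ar sweep; then ethyl vinyl ether; chromatography
Reagents that add atoms: none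
Why: Olefin cross-metathesis: the Ru alkylidene takes up the terminal C10=C11 olefin of 3 and the C1=C2 olefin of 4 in turn by [2+2] cycloaddition/cycloreversion through ruthenacyclobutanes, joining C10 of the acyl chain to C2 of 4 (C11 of the product) and expelling both terminal CH2 groups as ethylene, whose removal in the argon stream drives the equilibrium. The closest known reaction type is the cross-metathesis of 10-undecenoate esters with linear α-olefins, a pairing of two unhindered terminal olefins of equal reactivity. No ring is closed and no stereocentre is formed; the E/Z geometry of the new double bond is left uncontrolled because step 3 removes it. The step needs cross- over self-coupling, which the fivefold excess of cheap 4 together with secondary metathesis of the ester self-dimer should secure, and the hydrocarbon by-products (triacont-15-ene, surplus 4) differ so much in polarity from the phenolic ester 5 that silica should separate them. It also needs chain-length fidelity, i.e. no double-bond migration before metathesis, which the hydride-scavenging benzoquinone and the low temperature should ensure. The free phenol and the ester, eight methylenes away from the olefin, should neither chelate nor protonate the carbene, so 3 can be used unprotected.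

**Step 3**
Reactants: 5 2-(4-hydroxyphenyl)ethyl pentacos-10-enoate
Product: 6 2-(4-hydroxyphenyl)ethyl pentacosanoate
Conditions: H2 (1 atm), 10% Pd/C, EtOAc/THF, rt; recrystallisation
Reagents that add atoms: none
Why: Heterogeneous catalytic hydrogenation (syn addition of H2 on Pd) should saturate the isolated 1,2-disubstituted C10=C11 bond of both geometric isomers to the same chain, while the phenol ring, the ester and the non-benzylic ArCH2CH2–O bond should be inert at 1 atm and room temperature.

**Compound list**
1 | tyrosol, 2-(4-hydroxyphenyl)ethanol | OCCc1ccc(O)cc1 | starting material
2 | undec-10-enoic acid | C=CCCCCCCCCC(=O)O | starting material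
3 | 2-(4-hydroxyphenyl)ethyl undec-10-enoate | C=CCCCCCCCCC(=O)OCCc1ccc(O)cc1 | intermediate
4 | hexadec-1-ene | CCCCCCCCCCCCCCC=C | starting material
5 | 2-(4-hydroxyphenyl)ethyl (E)-pentacos-10-enoate (E/Z mixture expected, drawn E) | CCCCCCCCCCCCCC/C=C/CCCCCCCCC(=O)OCCc1ccc(O)cc1 | intermediate
6 | 2-(4-hydroxyphenyl)ethyl pentacosanoate | CCCCCCCCCCCCCCCCCCCCCCCCC(=O)OCCc1ccc(O)cc1 | target

Total step count: 3
Longest linear sequence: 3 steps (1 → 3 → 5 → 6); 2 and 4 are purchased.

**Steps most likely to fail**

1. Step 2. Ruthenium-hydride-mediated double-bond migration ahead of productive metathesis would scramble the chain length into homologues that cannot be separated. Statistical self-metathesis and incomplete conversion of 3 would add to the loss. The fallback forms the same C10–C11 bond directly at the saturated level by a copper-catalysed sp3–sp3 coupling, with no alkene stage; it sets out from tyrosol 1 and comes back to the route at 6. Purchased 1-bromopentadecane (CCCCCCCCCCCCCCCBr) with Mg in THF should give pentadecylmagnesium bromide F1. F1 is coupled with purchased methyl 10-bromodecanoate (BrCCCCCCCCCC(=O)OC) under catalytic Li2CuCl4 with NMP in THF at 0 °C (Kochi-type alkyl–alkyl coupling, in which the ester should survive at this temperature) to give methyl pentacosanoate F2. F2 and 1 with Novozym 435 at 70 °C under reduced pressure, which removes the methanol, should then give 6 by chemoselective transesterification at the aliphatic OH.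

2. Step 1. The equilibrium esterification may stall through water held on the immobilised enzyme, or acyl transfer may be slow because tyrosol dissolves poorly in the non-polar medium. The fallback is a Mitsunobu esterification, which sets out from 1 and 2 and comes back at 3: PPh3, DIAD, THF, 0 °C to rt. Here the aliphatic alcohol, not the acid, is activated, so the phenol cannot be acylated, and the carboxylic acid should outcompete the far less acidic phenol as pronucleophile. No compound outside the list is made on this way (none F0).

3. Step 3. Saturation may stay incomplete through poisoning of the palladium by carried-over ruthenium or quinone residues, or through deposition of the waxy substrate and product on the catalyst. The fallback is a metal-free diimide reduction, which sets out from 5 and comes back at 6: TsNHNH2, NaOAc, DME/H2O, reflux. Diimide generated in the flask should deliver H2 in a concerted syn fashion to the isolated alkene only. No compound outside the list is made on this way (none F0).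

**Further compounds**
F1 | step 2 | pentadecylmagnesium bromide | CCCCCCCCCCCCCCC[Mg]Br
F2 | step 2 | methyl pentacosanoate | CCCCCCCCCCCCCCCCCCCCCCCCC(=O)OC
F0 | step 1 | none | none
F0 | step 3 | none | none
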